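(The earlier runs and the new flask stem from a simulated flask with constants of no real substance.)

Read at 30 min, this flask stands far beyond the amber run, the same flask followed so far, whose last reading is at 4.00 min.

| flask | starting material | acid | protic impurity | scavenger | remark | time |
|---|---|---|---|---|---|---|
| amber | 0.010 M | 0.030 mM | 10 mM | 0.015 M | the very flask that is asked about, followed so far |  |
| flask | 0.010 M | 0.0300 mM | 10.0 mM | 0.0150 M |  | 30 min |

amber run (percent of the starting material charged)

| time / min | starting material / % | target / % |
|---|---|---|
| 0.200 | 97 | 0 |
| 0.500 | 89 | 0 |
| 1.00 | 76 | 4 |
| 1.50 | 68 | 4 |
| 2.00 | 59 | 7 |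
| 3.00 | 48 | 11 |
| 4.00 | 40 | 9 |

(standard deviation of a reading: 1.5 percentage points)

* part of the starting material that has reacted at 30 min
* pH of the solution at 30 min

- acid is the free proton; pH is minus the decimal logarithm of its molar concentration
- what has gone from starting material into another species counts as reacted, even if it can come back

Two extreme flasks bracket the answer, and both start from that last reading, 40% of the charge left. In the first, the loss stays pseudo-first-order at 0.229 min⁻¹, which leaves 0.104% at 30 min. In the second, each starting material lost takes one protic impurity with it; the two are charged equally, so one over the remaining fraction climbs in a straight line. Its slope, that rise per minute, is the pair constant, read as 0.375 min⁻¹, and it leaves 8.16%.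

The correction is the target. The last amber reading puts it at about 15.0% of the loss, a ratio of scattered readings, and I assume that part spares the impurity, so I put this flask between the two: 91.8% to 99.9% reacted.

The forecast says 96% and pH 4.52, adding that “A reversible step, or acid decay, would leave a few percent”.

    starting material + weak acid → side product (k = 23.0 M⁻¹ min⁻¹)
    starting material + protic impurity → quenched substrate (k = 22.0 M⁻¹ min⁻¹)
    weak acid + scavenger → scavenged by-product (k = 13.0 M⁻¹ min⁻¹)
    starting material → weak acid + target (k = 1.30 × 10⁻⁴ min⁻¹)
    starting material + acid → weak acid + acid + target (k = 1300 M⁻¹ min⁻¹)
    starting material + weak acid ⇌ idle adduct, settled at all times (K = 4000 M⁻¹)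
    weak acid ⇌ conjugate base + acid, settled at all times (K = 1.00 × 10⁻⁸ M)

The flask gives 96.0% reacted and pH 4.52, as forecast and inside my window, with 3.95% starting material left, 4.38% idle adduct counted as reacted, and acid at 100% of its charge. That answer moves by 5 points with protic impurity at 5.34 mM or a reading at 14.7 min. The same flask read at 12 min gets from the same two constants a window of 81.8% to 93.6%, and it stands at 88.4%.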